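**The decision.** Time is the open setting for the summer flask: it has been followed to 3.00 h, and the question is whether leaving it until 10 h gains any J or whether it can be stopped sooner.

common to all: G 0.30 M; L 0.30 mM
- summer: the very flask that is asked about, followed so far
- flask: time 10 h

summer run (percent of the G charged)

| time / h | G / % | J / % | X / % |
|---|---|---|---|
| 0.417 | 12.1 | 67.6 | 22.1 |
| 1.00 | 1.1 | 69.8 | 27.5 |
| 2.00 | 2.1 | 70.3 | 29.0 |
| 3.00 | 2.3 | 71.8 | 26.8 |

(standard deviation of a reading: 1 percentage point)

- the state of affairs at 10 h: stopped, and by what, or still going (it is still moving / forward and back rates have come level / no working catalyst is left)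
- conversion of G at 10 h
- amount of J at 10 h, in percent of the G charged
- amount of X at 10 h, in percent of the G charged
- amount of J if the flask were left three thousand times as long, in percent of the G charged

- the numbers in the tables scatter by 1 percentage point (one standard deviation)
- the reaction counts as stopped when no species that holds the G changes by six tenths of a point or more over the second half of the time

**The early reading.** G reads 1.1% at 1.00 h, and between 0.417 h and 1.00 h the readings of X gain 5.4 percentage points and those of J 2.2 points, more for X than for J. So J and X are probably still exchanging at that stage, and the useful question is how fast X forms from J compared with how fast it returns.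

**The level ratio.** Suppose J turns into X and X back into J. Dividing the back rate by the forward rate removes time, leaving c_X/c_J over the value at which the two rates are equal. That value, the level ratio ρ, the c_X/c_J at which X stops gaining on J, is read from the summed readings from 1.00 h on as 0.393. This is thermodynamic control of J against X. At 0.417 h the ratio reads 0.327, lower than ρ, so these readings put the back rate then at about 83.2% of the forward rate.

**The reckoning.** The same late readings leave G at 1.83%. Dividing the rest in the ratio ρ gives J 70.5% and X 27.7%. If the rates are level, waiting until 10 h adds no J, so the next run can be stopped early.

**The forecast.** The forecast gives "forward and back rates have come level" at 10 h, conversion 98.2%, J 70.5%, X 27.8% and 70.5% J after a very long time, on the ground of “the three species relaxing toward a common equilibrium”.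

**The result.** The flask at 10 h shows "forward and back rates have come level", with conversion 98.4%, J 71.3%, X 27.1%, and 71.3% J when left very much longer.

    G + L ⇌ E (K = 40.0 L mol⁻¹, k = 496 L mol⁻¹ min⁻¹)
    E ⇌ L + J (K = 1.14 M, k = 132 min⁻¹)
    J + L ⇌ X + L, rate k3*[L]*[J] forward; the back reaction follows from the equilibrium constant (K = 0.380, k = 197 L mol⁻¹ min⁻¹)

**Ratio reused.** From conversion 98.4%, ρ gives J 70.6%, and the flask holds 71.3%. A neighbouring flask read at 40 h, with conversion 98.4%, gets 70.6% from the same ρ and holds 71.3% J. J stays there mainly because X runs back to J: in the run without that back step, X at 10 h stands at 100% instead of 27.1%, a difference of 73 points.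

The numbers in the tables come from a simulation with made-up constants; the scatter is artificial.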